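The target is what I can read in these flasks, so I ask one thing of it: what share of the starting material charged has become target by 30 min?

| flask | starting material | partner | time |
|---|---|---|---|
| Thursday's | 0.300 M | 0.360 M |  |
| Wednesday's | 0.300 M | 0.720 M |  |
| Monday's | 0.150 M | 0.360 M |  |
| Tuesday's | 0.0650 M | 0.360 M | 30 min |

| Thursday's run: time / min | Thursday's run: [target] / M | Wednesday's run: time / min | Wednesday's run: [target] / M | Monday's run: time / min | Monday's run: [target] / M |
|---|---|---|---|---|---|
| 1.2 | 0.0045 | 1.2 | 0.0094 | 1.2 | 0.0031 |
| 2.3 | 0.0100 | 2.3 | 0.0145 | 2.3 | 0 |
| 4.3 | 0.0158 | 4.3 | 0.0323 | 4.3 | 0.0064 |
| 8.3 | 0.0295 | 8.3 | 0.0716 | 8.3 | 0.0097 |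
| 16 | 0.0579 | 16 | 0.1118 | 16 | 0.0186 |
| 30 | 0.0839 | 30 | 0.0931 | 30 | 0.0281 |

(standard deviation of a reading: 0.002 M)

- Overall: starting material + partner -> target.
- Constant volume, constant temperature.
- "The second partner" is partner.
- An order is taken over about fifteen percent of the charge, up and down.

- reaction order in [partner] at the outset, round the charge of the Thursday's run, defined at two percent of the starting material turned into target
- reaction order in [starting material] at the outset, round the charge of the Thursday's run, defined at two percent of the starting material turned into target (one fixed amount of target, the same in the runs compared)
- target in the Tuesday's run at 30 min, as a share of the starting material charged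

I build the flask up one process at a time. With the main step by itself, starting material plus partner, and partner taken as constant at its charge (pseudo-first-order), the share doesn't depend on the charge of starting material, so Tuesday's flask would copy Monday's 18.7%.

But Thursday's flask, with the same partner, reads 28.0%, more than Monday's, so a second process grows with the charge. I go to logarithms: the logarithm of the ratio of two shares over the logarithm of the ratio of their charges, at equal partner and equal time, reads 0.578 between these flasks. This is my share exponent, and it is zero for a step first order in starting material. The scatter of Monday's reading moves it by 0.0992. Carried down to Tuesday's charge, it lowers the share from 18.7% to 11.6%.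

The third process shows in Wednesday's flask, where target falls from 0.1118 M to 0.0931 M, so target is being lost. If that loss goes as target times partner, it takes about the same fraction from Monday's, Thursday's and Tuesday's flasks and cancels in the exponent, so I stay at 11.6%.

The forecast says 1.05 in partner, 1.6 in starting material and 13%, a little above my share, and it notes that the order “could be a mix of first- and second-order paths”.

The flask gives 1.1 in partner, 1.1 in starting material and 13.2%.

    starting material + partner → target (0.02448 L mol⁻¹ min⁻¹)
    target + partner → side product (0.09660 L mol⁻¹ min⁻¹)
    starting material + partner + target → 2 target (1.422 L² mol⁻² min⁻¹)
    starting material → decomposed substrate (0.01938 min⁻¹)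

From Monday's flask down to Tuesday's the share exponent reads 0.422, and on the rates of Monday's and Thursday's flasks at equal target it reads 0.220, both below 0.578. In Thursday's flask the main step ran first, and the target-fed step passed it once target exceeded 0.0172 M, as the reading of 0.0295 M at 8.3 min had done. In Tuesday's flask target stood at 0.00855 M at 30 min, still under that mark, and there, with partner taken at its charge, decomposition took starting material faster than both target-making steps together, at 0.0194 min⁻¹ against 0.0132 min⁻¹.

(The earlier runs and the new flask were generated by integration for substances that don't exist; the scatter is artificial.)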